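**Route in brief**

- Retrosynthesis: after the phenol protecting groups, the only skeletal cut is the C2'–C6' biaryl bond between the two B rings. Behind it lie the C5'–heteroatom bonds of the two halves (both traced to one C5'–B bond) and the two C3–O gallate ester bonds, which leads back to (−)-epicatechin and gallic acid.
- Enabling feature: the axis joins a pyrogallol ring B whose O3' is ortho to the axis and a catechol ring B whose other ortho carbon, C5', bears only H. A sulfur atom parked on C5' can be bonded to O3'; the O–S pair relays a [3,3] shift that makes C2'–C6', and the sulfur is then cut out.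
- Forward order: all rings are bought (rings A, C and B with epicatechin, the galloyl ring with gallic acid). The ester is made at O3, one C5'-boronate is split into a phenol half and a methyl sulfoxide half, the halves are united, sulfur is removed and the phenols are released.
- Stereochemistry: C2 and C3 of both flavan units (all R) are those of (−)-epicatechin and no step touches them. The axis arises in the union under the influence of the two chromanyl groups.

Key step: step 12

Assumption: the given structure leaves the C2'–C6' axis undefined; the route fixes the constitution and the four stereocentres, and the atropisomeric diastereomers that step 12 can give are to be separated at compound 19.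

Numbering remark: primes are ring B positions; in the phenol half the hydroxylated carbon (C5' of the borylated precursor) is called C3', as in the pyrogallol ring of the target, and its free neighbour C2'. TBS = tert-butyldimethylsilyl.

**Step 1**
Reactants: 1 (−)-epicatechin
Product: 2 3',4'-O-diphenylmethylene-(−)-epicatechin
Conditions: Ph2CCl2, K2CO3, MeCN, rt
Reagents that add atoms: dichlorodiphenylmethane ClC(Cl)(c1ccccc1)c1ccccc1
Why: Ketalisation by double O-alkylation with the gem-dichloride can close a five-membered ring only on the ring B catechol, because the ring A phenols are meta to each other and the 3-OH is far less acidic.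

**Step 2**
Reactants: 2 3',4'-O-diphenylmethylene-(−)-epicatechin
Product: 3 5,7-di-O-TBS-3',4'-O-diphenylmethylene-(−)-epicatechin
Conditions: TBSCl (2.2 equiv), imidazole, DMF, 0 °C → rt
Reagents that add atoms: tert-butyldimethylsilyl chloride CC(C)(C)[Si](C)(C)Cl
Why: Imidazole-mediated silylation is much faster at the two acidic ring A phenols than at the axial, hindered secondary 3-OH, which should stay free.

**Step 3**
Reactants: 4 gallic acid
Product: 6 3,4,5-tris(tert-butyldimethylsilyloxy)benzoic acid, via silyl ester 5 (not isolated)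
Conditions: TBSCl (excess), imidazole, DMF, rt; then AcOH/THF/H2O (3:1:1), rt
Reagents that add atoms: tert-butyldimethylsilyl chloride CC(C)(C)[Si](C)(C)Cl
Why: Exhaustive silylation followed by mild acidolysis uses the much higher lability of the silyl ester bond compared with aryl silyl ethers.

**Step 4**
Reactants: 3 5,7-di-O-TBS-3',4'-O-diphenylmethylene-(−)-epicatechin; 6 3,4,5-tris(tert-butyldimethylsilyloxy)benzoic acid
Product: 7 silyl-protected epicatechin gallate diphenylmethylene ketal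
Conditions: DCC, DMAP (cat.), CH2Cl2, 0 °C → rt
Reagents that add atoms: none
Why: Steglich esterification (carbodiimide activation, DMAP acyl transfer) acylates the 3-OH at oxygen, so C3 keeps its R configuration.

**Step 5**
Reactants: 7 silyl-protected epicatechin gallate diphenylmethylene ketal
Product: 8 silyl-protected epicatechin gallate with free ring B catechol
Conditions: H2 (1 atm), Pd(OH)2/C, EtOAc/THF, rt
Reagents that add atoms: none
Why: Catalytic hydrogenolysis cleaves the doubly benzylic C–O bonds of the benzophenone ketal far faster than the cyclic benzylic ether of ring C, and aryl silyl ethers and the ester are inert in a non-alcoholic solvent.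

**Step 6**
Reactants: 8 silyl-protected epicatechin gallate with free ring B catechol
Product: 9 silyl-protected epicatechin gallate ring B acetonide
Conditions: Me2C(OMe)2, camphorsulfonic acid (cat.), benzene, reflux (4 Å molecular sieves in a Soxhlet)
Reagents that add atoms: 2,2-dimethoxypropane COC(C)(C)OC
Why: Acid-catalysed transketalisation with removal of methanol gives a catechol mask without aryl C–H bonds and with tied-back oxygens, and it is installed only now because O3 is acylated and ring A is silylated, so the acid meets no free hydroxyl.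

**Step 7**
Reactants: 9 silyl-protected epicatechin gallate ring B acetonide
Product: 10 C5'-pinacolboronate
Conditions: B2pin2, [Ir(OMe)(cod)]2 (cat.), 4,4'-di-tert-butyl-2,2'-bipyridine (cat.), THF, 80 °C
Reagents that add atoms: bis(pinacolato)diboron CC1(C)OB(OC1(C)C)B1OC(C)(C)C(C)(C)O1
Why: Iridium-catalysed aromatic C–H borylation is governed by sterics, and C5'–H is the only aryl C–H flanked by a hydrogen and a tied-back dioxole oxygen, whereas every other one sits next to the chromanyl-bearing carbon, a silyl ether or the ester-bearing carbon.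

**Step 8**
Reactants: 10 C5'-pinacolboronate
Product: 12 phenol half with one free ring B hydroxyl, via aryl borate 11 (not isolated)
Conditions: Me3NO (anhydrous), THF, 50 °C; then aq. NH4Cl
Reagents that add atoms: trimethylamine N-oxide C[N+](C)(C)[O-]
Why: The amine N-oxide adds to boron and triggers a 1,2-aryl shift from boron to oxygen (the migration known from peroxide oxidation of boranes) without aqueous base, so the aryl silyl ethers should survive, and the borate is hydrolysed on work-up.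

**Step 9**
Reactants: 10 C5'-pinacolboronate
Product: 13 C5'-boronic acid
Conditions: NaIO4, NH4OAc, acetone/H2O, rt
Reagents that add atoms: water O
Why: Periodate glycol cleavage destroys the pinacol released in the hydrolysis equilibrium, which drives the boronate to the free boronic acid under nearly neutral conditions.

**Step 10**
Reactants: 13 C5'-boronic acid
Product: 14 C5'-methyl sulfide
Conditions: S-methyl 4-methylbenzenethiosulfonate, CuSO4 (cat.), 1,10-phenanthroline (cat.), NaHCO3, MeOH/THF, rt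
Reagents that add atoms: S-methyl 4-methylbenzenethiosulfonate CSS(=O)(=O)c1ccc(C)cc1
Why: Copper-catalysed deborylative thiolation (a Chan–Lam-type C–S coupling with an electrophilic sulfur donor) transfers the methylsulfanyl group to the boron-bearing carbon at room temperature under weakly basic conditions.

**Step 11**
Reactants: 14 C5'-methyl sulfide
Product: 15 C5'-methyl sulfoxide (both sulfur epimers)
Conditions: mCPBA (1.0 equiv), CH2Cl2, −78 → −40 °C
Reagents that add atoms: 3-chloroperoxybenzoic acid OOC(=O)c1cccc(Cl)c1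
Why: Electrophilic oxygen transfer from one equivalent of peracid to the soft sulfide at low temperature stops at the sulfoxide, and the epimer mixture is acceptable because the sulfur centre disappears in step 12.

**Step 12**
Reactants: 12 phenol half with one free ring B hydroxyl; 15 C5'-methyl sulfoxide
Product: 19 2-hydroxy-2'-methylsulfanyl biaryl dimer, via acyloxysulfonium salt 16 (not isolated), via aryloxysulfonium salt 17 (not isolated), via thionium dienone 18 (not isolated)
Conditions: (CF3CO)2O, CH2Cl2, −40 °C → rt; then aq. NaHCO3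
Reagents that add atoms: none
Why: (CF3CO)2O acylates the sulfoxide oxygen of 15 to give 16, and the only free hydroxyl of 12 (O3') displaces trifluoroacetate at sulfur to give 17, in which the two B rings are held by a temporary S–O bond. A charge-accelerated [3,3] sigmatropic shift through the six-atom array C2'–C3'–O–S–C5'–C6' then forms the C2'–C6' bond as the S–O bond breaks, giving 18, and two proton shifts restore both arenes to give 19. The closest known reaction type is the dehydrative coupling of aryl methyl sulfoxides with phenols (interrupted Pummerer activation, then sulfonium [3,3] rearrangement) to 2-hydroxy-2'-methylsulfanylbiaryls, which extends to hindered binaphthyl-type products. No ring is closed, since the six-membered array exists only in the transition state. No stereocentre is created: the sulfur centre of 15 is consumed, and the new axis is set under control of the two (2R)-chromanyl groups beside the reacting carbons, the atropisomers being separable diastereomers. The step needs O–S bond formation instead of C-sulfenylation of ring A or Pummerer reaction at S–CH3, and a shift onto one carbon of each ring; this is secured because 12 has one free phenol, on each ring B only one carbon next to the tethered heteroatom still bears hydrogen (C2' beside O3', C6' beside sulfur), and C6 and C8 are flanked by silyl ethers.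

**Step 13**
Reactants: 19 2-hydroxy-2'-methylsulfanyl biaryl dimer
Product: 20 desulfurised protected theasinensin F
Conditions: Raney Ni (W-2, washed neutral), EtOH/THF, rt → 40 °C
Reagents that add atoms: none
Why: Raney nickel hydrogenolysis of the aryl C–S bond (reductive desulfurisation) is standard for aryl methyl sulfides and for flavan thioethers, ring C, esters and aryl silyl ethers should persist, and the axis stays tri-ortho-substituted and is expected to keep its configuration.

**Step 14**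
Reactants: 20 desulfurised protected theasinensin F
Product: 21 theasinensin F bis-acetonide
Conditions: Et3N·3HF, THF, rt, argon
Reagents that add atoms: none
Why: Fluoride-induced Si–O cleavage, driven by the strong Si–F bond, should remove all ten aryl silyl ethers in a slightly acidic medium that neither cleaves the gallate esters nor epimerises C2.

**Step 15**
Reactants: 21 theasinensin F bis-acetonide
Product: 22 theasinensin F
Conditions: CF3CO2H/H2O (9:1), degassed, 0 °C → rt, argon; evaporation, Sephadex LH-20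
Reagents that add atoms: none
Why: Aqueous acid hydrolysis of the two catechol isopropylidene ketals gives only acetone beside volatile reagents, and exclusion of oxygen protects the pyrogallol units.

**Compound list**

1 | (−)-epicatechin, (2R,3R)-2-(3,4-dihydroxyphenyl)chroman-3,5,7-triol | O[C@@H]1Cc2c(O)cc(O)cc2O[C@@H]1c1ccc(O)c(O)c1 | starting material

2 | 3',4'-O-diphenylmethylene-(−)-epicatechin, (2R,3R)-2-(2,2-diphenyl-1,3-benzodioxol-5-yl)chroman-3,5,7-triol | O[C@@H]1Cc2c(O)cc(O)cc2O[C@@H]1c1ccc2OC(c3ccccc3)(c3ccccc3)Oc2c1 | intermediate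

3 | 5,7-di-O-TBS-3',4'-O-diphenylmethylene-(−)-epicatechin (2R,3R; 3-OH free) | O[C@@H]1Cc2c(O[Si](C)(C)C(C)(C)C)cc(O[Si](C)(C)C(C)(C)C)cc2O[C@@H]1c1ccc2OC(c3ccccc3)(c3ccccc3)Oc2c1 | intermediate

4 | gallic acid | O=C(O)c1cc(O)c(O)c(O)c1 | starting material

5 | tert-butyldimethylsilyl 3,4,5-tris(tert-butyldimethylsilyloxy)benzoate (not isolated) | O=C(O[Si](C)(C)C(C)(C)C)c1cc(O[Si](C)(C)C(C)(C)C)c(O[Si](C)(C)C(C)(C)C)c(O[Si](C)(C)C(C)(C)C)c1 | intermediate

6 | 3,4,5-tris(tert-butyldimethylsilyloxy)benzoic acid | O=C(O)c1cc(O[Si](C)(C)C(C)(C)C)c(O[Si](C)(C)C(C)(C)C)c(O[Si](C)(C)C(C)(C)C)c1 | intermediate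

7 | (2R,3R)-5,7-bis(TBSO)-2-(2,2-diphenyl-1,3-benzodioxol-5-yl)chroman-3-yl 3,4,5-tris(TBSO)benzoate | O=C(O[C@@H]1Cc2c(O[Si](C)(C)C(C)(C)C)cc(O[Si](C)(C)C(C)(C)C)cc2O[C@@H]1c1ccc2OC(c3ccccc3)(c3ccccc3)Oc2c1)c1cc(O[Si](C)(C)C(C)(C)C)c(O[Si](C)(C)C(C)(C)C)c(O[Si](C)(C)C(C)(C)C)c1 | intermediate

8 | (2R,3R)-5,7-bis(TBSO)-2-(3,4-dihydroxyphenyl)chroman-3-yl 3,4,5-tris(TBSO)benzoate | O=C(O[C@@H]1Cc2c(O[Si](C)(C)C(C)(C)C)cc(O[Si](C)(C)C(C)(C)C)cc2O[C@@H]1c1ccc(O)c(O)c1)c1cc(O[Si](C)(C)C(C)(C)C)c(O[Si](C)(C)C(C)(C)C)c(O[Si](C)(C)C(C)(C)C)c1 | intermediate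

9 | (2R,3R)-5,7-bis(TBSO)-2-(2,2-dimethyl-1,3-benzodioxol-5-yl)chroman-3-yl 3,4,5-tris(TBSO)benzoate | O=C(O[C@@H]1Cc2c(O[Si](C)(C)C(C)(C)C)cc(O[Si](C)(C)C(C)(C)C)cc2O[C@@H]1c1ccc2OC(C)(C)Oc2c1)c1cc(O[Si](C)(C)C(C)(C)C)c(O[Si](C)(C)C(C)(C)C)c(O[Si](C)(C)C(C)(C)C)c1 | intermediate

10 | C5'-pinacolboronate of 9 (boron on benzodioxole C7, ortho to the dioxole oxygen) | O=C(O[C@@H]1Cc2c(O[Si](C)(C)C(C)(C)C)cc(O[Si](C)(C)C(C)(C)C)cc2O[C@@H]1c1cc(B3OC(C)(C)C(C)(C)O3)c3OC(C)(C)Oc3c1)c1cc(O[Si](C)(C)C(C)(C)C)c(O[Si](C)(C)C(C)(C)C)c(O[Si](C)(C)C(C)(C)C)c1 | intermediate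

11 | aryl pinacol borate, ArO–Bpin at the former C–B carbon (not isolated) | O=C(O[C@@H]1Cc2c(O[Si](C)(C)C(C)(C)C)cc(O[Si](C)(C)C(C)(C)C)cc2O[C@@H]1c1cc(OB3OC(C)(C)C(C)(C)O3)c3OC(C)(C)Oc3c1)c1cc(O[Si](C)(C)C(C)(C)C)c(O[Si](C)(C)C(C)(C)C)c(O[Si](C)(C)C(C)(C)C)c1 | intermediate

12 | phenol half: (2R,3R)-5,7-bis(TBSO)-2-(7-hydroxy-2,2-dimethyl-1,3-benzodioxol-5-yl)chroman-3-yl 3,4,5-tris(TBSO)benzoate | O=C(O[C@@H]1Cc2c(O[Si](C)(C)C(C)(C)C)cc(O[Si](C)(C)C(C)(C)C)cc2O[C@@H]1c1cc(O)c2OC(C)(C)Oc2c1)c1cc(O[Si](C)(C)C(C)(C)C)c(O[Si](C)(C)C(C)(C)C)c(O[Si](C)(C)C(C)(C)C)c1 | intermediate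

13 | C5'-boronic acid (B(OH)2 on benzodioxole C7) | O=C(O[C@@H]1Cc2c(O[Si](C)(C)C(C)(C)C)cc(O[Si](C)(C)C(C)(C)C)cc2O[C@@H]1c1cc(B(O)O)c2OC(C)(C)Oc2c1)c1cc(O[Si](C)(C)C(C)(C)C)c(O[Si](C)(C)C(C)(C)C)c(O[Si](C)(C)C(C)(C)C)c1 | intermediate

14 | C5'-methyl sulfide (SCH3 on benzodioxole C7) | O=C(O[C@@H]1Cc2c(O[Si](C)(C)C(C)(C)C)cc(O[Si](C)(C)C(C)(C)C)cc2O[C@@H]1c1cc(SC)c2OC(C)(C)Oc2c1)c1cc(O[Si](C)(C)C(C)(C)C)c(O[Si](C)(C)C(C)(C)C)c(O[Si](C)(C)C(C)(C)C)c1 | intermediate

15 | sulfoxide half: C5'-methylsulfinyl compound, both sulfur epimers | O=C(O[C@@H]1Cc2c(O[Si](C)(C)C(C)(C)C)cc(O[Si](C)(C)C(C)(C)C)cc2O[C@@H]1c1cc(S(C)=O)c2OC(C)(C)Oc2c1)c1cc(O[Si](C)(C)C(C)(C)C)c(O[Si](C)(C)C(C)(C)C)c(O[Si](C)(C)C(C)(C)C)c1 | intermediate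

16 | aryl(methyl)(trifluoroacetoxy)sulfonium trifluoroacetate from 15 (not isolated) | O=C(O[C@@H]1Cc2c(O[Si](C)(C)C(C)(C)C)cc(O[Si](C)(C)C(C)(C)C)cc2O[C@@H]1c1cc([S+](C)OC(=O)C(F)(F)F)c2OC(C)(C)Oc2c1)c1cc(O[Si](C)(C)C(C)(C)C)c(O[Si](C)(C)C(C)(C)C)c(O[Si](C)(C)C(C)(C)C)c1.[O-]C(=O)C(F)(F)F | intermediate

17 | aryloxysulfonium trifluoroacetate: sulfur bonded to CH3, to C5' of the catechol half and to O3' of the phenol half (not isolated) | O=C(O[C@@H]1Cc2c(O[Si](C)(C)C(C)(C)C)cc(O[Si](C)(C)C(C)(C)C)cc2O[C@@H]1c1cc([S+](C)Oc3cc([C@H]5Oc6cc(O[Si](C)(C)C(C)(C)C)cc(O[Si](C)(C)C(C)(C)C)c6C[C@H]5OC(=O)c5cc(O[Si](C)(C)C(C)(C)C)c(O[Si](C)(C)C(C)(C)C)c(O[Si](C)(C)C(C)(C)C)c5)cc4OC(C)(C)Oc34)c2OC(C)(C)Oc2c1)c1cc(O[Si](C)(C)C(C)(C)C)c(O[Si](C)(C)C(C)(C)C)c(O[Si](C)(C)C(C)(C)C)c1.[O-]C(=O)C(F)(F)F | intermediate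

18 | dearomatised [3,3] product: cyclohexadienone (former phenol ring, sp3 C2') bonded to sp3 C6' of a cyclohexadienylidene methylsulfonium, trifluoroacetate salt, the two sp3 centres transient (not isolated) | O=C(O[C@@H]1Cc2c(O[Si](C)(C)C(C)(C)C)cc(O[Si](C)(C)C(C)(C)C)cc2O[C@@H]1C1=CC2=C(OC(C)(C)O2)C(=[S+]C)C1C3C(=O)C4=C(OC(C)(C)O4)C=C3[C@H]5Oc6cc(O[Si](C)(C)C(C)(C)C)cc(O[Si](C)(C)C(C)(C)C)c6C[C@H]5OC(=O)c5cc(O[Si](C)(C)C(C)(C)C)c(O[Si](C)(C)C(C)(C)C)c(O[Si](C)(C)C(C)(C)C)c5)c1cc(O[Si](C)(C)C(C)(C)C)c(O[Si](C)(C)C(C)(C)C)c(O[Si](C)(C)C(C)(C)C)c1.[O-]C(=O)C(F)(F)F | intermediate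

19 | biaryl dimer: 6,6'-linked bis(2,2-dimethyl-1,3-benzodioxole) with 7-OH on one ring, 7'-SCH3 on the other and a (2R,3R)-5,7-bis(TBSO)-3-[tris(TBSO)galloyloxy]chroman-2-yl group at C5 and C5' | O=C(O[C@@H]1Cc2c(O[Si](C)(C)C(C)(C)C)cc(O[Si](C)(C)C(C)(C)C)cc2O[C@@H]1c1cc2OC(C)(C)Oc2c(SC)c1-c1c([C@H]2Oc3cc(O[Si](C)(C)C(C)(C)C)cc(O[Si](C)(C)C(C)(C)C)c3C[C@H]2OC(=O)c2cc(O[Si](C)(C)C(C)(C)C)c(O[Si](C)(C)C(C)(C)C)c(O[Si](C)(C)C(C)(C)C)c2)cc2OC(C)(C)Oc2c1O)c1cc(O[Si](C)(C)C(C)(C)C)c(O[Si](C)(C)C(C)(C)C)c(O[Si](C)(C)C(C)(C)C)c1 | intermediate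

20 | desulfurised protected theasinensin F (19 with H in place of SCH3) | O=C(O[C@@H]1Cc2c(O[Si](C)(C)C(C)(C)C)cc(O[Si](C)(C)C(C)(C)C)cc2O[C@@H]1c1cc2OC(C)(C)Oc2cc1-c1c([C@H]2Oc3cc(O[Si](C)(C)C(C)(C)C)cc(O[Si](C)(C)C(C)(C)C)c3C[C@H]2OC(=O)c2cc(O[Si](C)(C)C(C)(C)C)c(O[Si](C)(C)C(C)(C)C)c(O[Si](C)(C)C(C)(C)C)c2)cc2OC(C)(C)Oc2c1O)c1cc(O[Si](C)(C)C(C)(C)C)c(O[Si](C)(C)C(C)(C)C)c(O[Si](C)(C)C(C)(C)C)c1 | intermediate

21 | theasinensin F bis-acetonide (all silyl ethers removed, both ring B acetonides in place) | O=C(O[C@@H]1Cc2c(O)cc(O)cc2O[C@@H]1c1cc2OC(C)(C)Oc2cc1-c1c([C@H]2Oc3cc(O)cc(O)c3C[C@H]2OC(=O)c2cc(O)c(O)c(O)c2)cc2OC(C)(C)Oc2c1O)c1cc(O)c(O)c(O)c1 | intermediate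

22 | theasinensin F (2R,3R,2R,3R) | O=C(O[C@@H]1Cc2c(O)cc(O)cc2O[C@@H]1c1cc(O)c(O)cc1-c1c([C@H]2Oc3cc(O)cc(O)c3C[C@H]2OC(=O)c2cc(O)c(O)c(O)c2)cc(O)c(O)c1O)c1cc(O)c(O)c(O)c1 | target

**Step count and risk**

Total step count: 15.
Longest linear sequence: 13 steps (steps 1, 2, 4, 5, 6, 7, 9, 10, 11, 12, 13, 14, 15, from 1 to 22).

The three steps most likely to fail:

1. Step 12. The shift through the crowded six-atom array, flanked by two chromanyl groups, may be slower than heterolysis of the S–O bond (net oxidation of the phenol and return of the sulfide) or Pummerer loss at the S-methyl group, and the atropisomer ratio may be poor. The fallback sets out from boronic acid 13 and comes back at 20; it replaces the sulfur tether by an iodine tether with longer, looser bonds. Ipso-iododeboronation (N-iodosuccinimide, MeCN) should give the C5'-iodide F1. Oxidation with mCPBA in AcOH should give the diacetoxyiodoarene F2 (trivalent iodine). Ligand exchange with phenol 12 and the analogous [3,3] shift of the aryloxyiodane (CF3CO2H, CH2Cl2), a known route to 2-hydroxy-2'-iodobiaryls, should give the 2-hydroxy-2'-iodobiaryl F3. Hydrodeiodination (H2, Pd/C, NaOAc, EtOAc) then gives 20.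

2. Step 13. Hydrogenolysis at a sulfur buried beside the axis and shielded by ten silyl groups may be too slow, and forcing it invites cleavage of the benzylic C2–O1 bonds. The fallback sets out from 19 and comes back at 21; it reverses the order of the last operations. Et3N·3HF in THF should first remove the ten silyl ethers to give the desilylated sulfide F4. Raney Ni in EtOH is then applied to this small polar polyphenol, the setting in which flavan thioethers are classically desulfurised, and gives 21.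

3. Step 10. Protodeboronation of the electron-rich, ortho-oxygenated boronic acid and methanolysis of aryl silyl ethers under bicarbonate may compete with C–S bond formation. The fallback sets out from phenol 12 and comes back at 14; it builds the C–S bond by palladium catalysis instead of from boron. Triflation (Tf2O, pyridine, CH2Cl2) should give the C5'-triflate F5. C–S coupling with NaSMe (Pd2(dba)3, Xantphos, toluene, 80 °C) should then give 14.

**Further compounds**

F1 | step 12 | C5'-iodide (iodine in place of boron in 13) | O=C(O[C@@H]1Cc2c(O[Si](C)(C)C(C)(C)C)cc(O[Si](C)(C)C(C)(C)C)cc2O[C@@H]1c1cc(I)c2OC(C)(C)Oc2c1)c1cc(O[Si](C)(C)C(C)(C)C)c(O[Si](C)(C)C(C)(C)C)c(O[Si](C)(C)C(C)(C)C)c1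

F2 | step 12 | C5'-(diacetoxyiodo)arene | O=C(O[C@@H]1Cc2c(O[Si](C)(C)C(C)(C)C)cc(O[Si](C)(C)C(C)(C)C)cc2O[C@@H]1c1cc(I(OC(C)=O)OC(C)=O)c2OC(C)(C)Oc2c1)c1cc(O[Si](C)(C)C(C)(C)C)c(O[Si](C)(C)C(C)(C)C)c(O[Si](C)(C)C(C)(C)C)c1

F3 | step 12 | 2-hydroxy-2'-iodobiaryl dimer (19 with I in place of SCH3) | O=C(O[C@@H]1Cc2c(O[Si](C)(C)C(C)(C)C)cc(O[Si](C)(C)C(C)(C)C)cc2O[C@@H]1c1cc2OC(C)(C)Oc2c(I)c1-c1c([C@H]2Oc3cc(O[Si](C)(C)C(C)(C)C)cc(O[Si](C)(C)C(C)(C)C)c3C[C@H]2OC(=O)c2cc(O[Si](C)(C)C(C)(C)C)c(O[Si](C)(C)C(C)(C)C)c(O[Si](C)(C)C(C)(C)C)c2)cc2OC(C)(C)Oc2c1O)c1cc(O[Si](C)(C)C(C)(C)C)c(O[Si](C)(C)C(C)(C)C)c(O[Si](C)(C)C(C)(C)C)c1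

F4 | step 13 | desilylated methylsulfanyl biaryl bis-acetonide (19 without its ten silyl groups) | O=C(O[C@@H]1Cc2c(O)cc(O)cc2O[C@@H]1c1cc2OC(C)(C)Oc2c(SC)c1-c1c([C@H]2Oc3cc(O)cc(O)c3C[C@H]2OC(=O)c2cc(O)c(O)c(O)c2)cc2OC(C)(C)Oc2c1O)c1cc(O)c(O)c(O)c1

F5 | step 10 | C5'-triflate of phenol 12 | O=C(O[C@@H]1Cc2c(O[Si](C)(C)C(C)(C)C)cc(O[Si](C)(C)C(C)(C)C)cc2O[C@@H]1c1cc(OS(=O)(=O)C(F)(F)F)c2OC(C)(C)Oc2c1)c1cc(O[Si](C)(C)C(C)(C)C)c(O[Si](C)(C)C(C)(C)C)c(O[Si](C)(C)C(C)(C)C)c1
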